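Start from the elm run: with 0.60 M of starting material, twice the ash charge, its target flattens at 23.4% of the charge, while ash, the flask asked about, flattens at 40.8%.

| flask | starting material | second substrate | free catalyst | temperature | remark | time |
|---|---|---|---|---|---|---|
| ash | 0.30 M | 0.15 M | 4.5 mM | 0 °C | the very flask that is asked about, followed so far |  |
| elm | 0.60 M | 0.15 M | 4.5 mM | 0 °C | run made earlier |  |
| flask | 0.30 M | 0.150 M | 4.5 mM | 0 °C |  | 20 min |

| run | time / min | target / % |
|---|---|---|
| ash | 1.00 | 37.9 |
| ash | 1.33 | 40.5 |
| ash | 2.00 | 40.8 |
| ash | 3.00 | 40.4 |
| ash | 5.00 | 41.2 |
| ash | 8.00 | 40.2 |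
| ash | 12.0 | 41.3 |
| elm | 0.500 | 15.4 |
| elm | 1.00 | 19.9 |
| elm | 1.50 | 23.2 |
| elm | 2.50 | 23.3 |
| elm | 3.00 | 23.1 |
| elm | 4.00 | 24.0 |

(scatter of a reading: 0.5 percentage points)

- percent here means starting material units held: one side product counts as two
- what is taken out of target is counted as made
- what may be going on: starting material + free catalyst <-> catalyst intermediate A; catalyst intermediate A -> free catalyst + target; second substrate + free catalyst <-> catalyst intermediate B; starting material + target -> side product; catalyst intermediate B -> free catalyst + second product
- the earlier runs do not show what temperature does; that part of a forecast is a guess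
- additions bring no volume worth counting

- teal: at 20 min add free catalyst, 50.0% of the amount charged, then wait 6.0 min
- ochre: change nothing and wait 6.0 min more
- grey: at 20 min raise the temperature by 15 K, then wait 6.0 min
- violet: at 20 min take out 90% of the target then present, then wait 6.0 min

* target, in percent of the starting material first charged, at 20 min
* what to do for the largest gain in target; "none" if nothing gains more than 2 percentage points (teal / ochre / grey / violet / none)
* target present, with what was taken out counted in, in percent of the starting material first charged, after teal
* target present, with what was taken out counted in, in percent of the starting material first charged, after grey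

Turn the question round: what must be true of ash for an option to gain more than 2 percentage points? Count in percent of the charge. Let M be the target made by the catalyst and E the target eaten by starting material, each eaten target taking one further unit of starting material with it. Target standing is then y = M − E, and starting material used is M + E. Once M + E reaches 100, M/E = (100 + y)/(100 − y). Take the flat stretch as that point: ash gives 2.38, and this is the split ratio S, target made per target eaten, a kind of selectivity factor. Its zero is the even case, S = 1, where y is 0. Elm, read the same way, gives 1.61, nearer that even case than ash.

If the split stayed at S, a gain of 2 points would need 4.9 points of unused starting material in ash at 20 min; with no target eaten at all it would still need 2 points, and in both cases a catalyst able to use it. Yet ash climbed from 37.9% to 40.5% within 0.330 min, then moved 0.5 points from 2.00 min to 12.0 min, less than the gain required. Commit to ash staying near 40.8%, with no option worth taking.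

The forecast gives 40.8%, best none, 40.9% after teal and 40.9% after grey, on the ground: “Once starting material is gone, target is stable”.

The flask gives 41.0%, best none, 41.0% after teal and 41.0% after grey.

    starting material + free catalyst ⇌ catalyst intermediate A (K = 54.3 L mol⁻¹, k = 10.7 L mol⁻¹ s⁻¹, Ea = 37.0 kJ mol⁻¹, ΔH = −34.0 kJ mol⁻¹)
    catalyst intermediate A → free catalyst + target (k = 3.03 s⁻¹, Ea = 61.0 kJ mol⁻¹)
    second substrate + free catalyst ⇌ catalyst intermediate B (K = 2.80 L mol⁻¹, k = 25.4 L mol⁻¹ s⁻¹, Ea = 39.0 kJ mol⁻¹, ΔH = 27.0 kJ mol⁻¹)
    starting material + target → side product (k = 0.165 L mol⁻¹ s⁻¹, Ea = 38.0 kJ mol⁻¹)
    catalyst intermediate B → free catalyst + second product (k = 1.36 s⁻¹, Ea = 65.0 kJ mol⁻¹)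
    (constants at 0 °C)

The result puts S for ash at 2.39, with starting material at 0% by 20.0 min; at 0.356 min target is being made 2.04 times as fast as it is used up. The neighbour with 0.018 M of free catalyst ends at 72.4% with starting material at 0%, so its S, further from the even case than that of ash, is 6.25.

Readings and results are simulated for substances that don't exist; noise was put on by code.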